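Ring A bears three contiguous carbon substituents: the alkyne at C6, the methide carbon C7 on C1 and resorcinol ring B on C2. The synthesis rests on cutting C2–C1' and C1–C7 at once, which leaves a C1–C2 aryne polarised by the neighbouring C6 alkynyl group. In a single operation an aryl fluoride (fluorine on C1, hydrogen on C2, alkyne on C6, protected hydroxymethyl on C5) is lithiated, loses LiF, takes up the ring B aryllithium at C2 and is captured at C1 by a protected 4-hydroxybenzaldehyde. Oxidation, a second aryllithium addition and acidic unmasking with loss of water then complete the quinone methide.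

Key step: step 8

Remark on numbering: ring A is the central benzene; C1 carries C7, C2 carries ring B (C1' to C6', oxygens on C2' and C4'), C5 carries the hydroxymethyl group and C6 the alkyne C8≡C9.

Assumption: the target is the open para-quinone methide of the given SMILES. It has no stereocenter and no double-bond isomerism at C7, because the quinonoid ring is symmetric. The cyclic ether that would arise if the 2'-hydroxyl of ring B added to C7 is taken to be the less favoured isomer under neutral conditions.

Step 1
Reactants: 1 4-hydroxybenzaldehyde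
Product: 2 4-(methoxymethoxy)benzaldehyde
Conditions: MOMCl, i-Pr2NEt, CH2Cl2, 0 °C → rt
Reagents that add atoms: chloromethyl methyl ether (MOMCl), COCCl
Why: O-alkylation of the phenol by the α-chloro ether under amine base (acetal protection) is routine and leaves the aldehyde untouched.

Step 2
Reactants: 2 4-(methoxymethoxy)benzaldehyde
Product: 3 1-ethynyl-4-(methoxymethoxy)benzene
Conditions: dimethyl (1-diazo-2-oxopropyl)phosphonate, K2CO3, MeOH, 0 °C → rt
Reagents that add atoms: dimethyl (1-diazo-2-oxopropyl)phosphonate, CC(=O)C(=[N+]=[N-])P(=O)(OC)OC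
Why: In this Ohira–Bestmann (Seyferth–Gilbert) homologation the methanolysis-released diazomethylphosphonate anion adds to the non-enolisable aldehyde and the derived alkylidene carbene rearranges by 1,2-hydrogen shift to the terminal alkyne, under mild base that the acetal tolerates.

Step 3
Reactants: 4 2-bromo-3-fluorobenzaldehyde; 3 1-ethynyl-4-(methoxymethoxy)benzene
Product: 5 3-fluoro-2-{[4-(methoxymethoxy)phenyl]ethynyl}benzaldehyde
Conditions: Pd(PPh3)2Cl2 (3 mol%), CuI (3 mol%), Et3N, THF, 50 °C
Reagents that add atoms: none
Why: In this Sonogashira coupling the ortho formyl and fluoro groups ease oxidative addition of zerovalent palladium into the C–Br bond, the copper acetylide of 3 delivers the alkynyl group, and the C–F bond stays inert.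

Step 4
Reactants: 5 3-fluoro-2-{[4-(methoxymethoxy)phenyl]ethynyl}benzaldehyde
Product: 6 (3-fluoro-2-{[4-(methoxymethoxy)phenyl]ethynyl}phenyl)methanol
Conditions: NaBH4, MeOH, 0 °C
Reagents that add atoms: none
Why: Borohydride reduction of the aryl aldehyde to the primary benzylic alcohol is chemoselective over the diaryl alkyne, the aryl fluoride and the acetal.

Step 5
Reactants: 6 (3-fluoro-2-{[4-(methoxymethoxy)phenyl]ethynyl}phenyl)methanol
Product: 7 1-fluoro-3-[(methoxymethoxy)methyl]-2-{[4-(methoxymethoxy)phenyl]ethynyl}benzene
Conditions: MOMCl, i-Pr2NEt, CH2Cl2, 0 °C → rt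
Reagents that add atoms: chloromethyl methyl ether (MOMCl), COCCl
Why: Acetal protection by O-alkylation masks the alcohol as a base-stable ether, so that no alkoxide sits next to the alkyne during the lithiation chemistry.

Step 6
Reactants: 8 4-bromoresorcinol
Product: 9 1-bromo-2,4-bis(methoxymethoxy)benzene
Conditions: MOMCl (2.5 equiv), i-Pr2NEt, CH2Cl2, 0 °C → rt
Reagents that add atoms: chloromethyl methyl ether (MOMCl), COCCl
Why: Twofold O-alkylation of the phenols gives the bis-acetal, whose ortho oxygen later stabilises the aryllithium by chelation.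

Step 7
Reactants: 10 4-bromophenol
Product: 11 1-bromo-4-(methoxymethoxy)benzene
Conditions: MOMCl, i-Pr2NEt, CH2Cl2, 0 °C → rt
Reagents that add atoms: chloromethyl methyl ether (MOMCl), COCCl
Why: The same phenol O-alkylation applies, and the aryl bromide is kept for bromine–lithium exchange in step 10.

Step 8
Reactants: 7 1-fluoro-3-[(methoxymethoxy)methyl]-2-{[4-(methoxymethoxy)phenyl]ethynyl}benzene; 9 1-bromo-2,4-bis(methoxymethoxy)benzene; 2 4-(methoxymethoxy)benzaldehyde
Product: 16 {2-[2,4-bis(methoxymethoxy)phenyl]-5-[(methoxymethoxy)methyl]-6-{[4-(methoxymethoxy)phenyl]ethynyl}phenyl}[4-(methoxymethoxy)phenyl]methanol (racemic), via ring B aryllithium 12 (not isolated), via C2-lithiated fluoroarene 13 (not isolated), via C1–C2 aryne 14 (not isolated), via C1 biaryllithium 15 (not isolated)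
Conditions: 9 (2 equiv), n-BuLi, THF, −78 °C; 7, lithium 2,2,6,6-tetramethylpiperidide (1.1 equiv), THF, −78 °C; combine, −78 → −35 °C; then 2 (3.5 equiv), −78 °C; aq NH4Cl, −78 °C
Reagents that add atoms: none
Why: Bromine–lithium exchange converts 9 into aryllithium 12, while the hindered amide removes the C2 proton of 7, the only one ortho to fluorine, to give 13; on warming 13 expels LiF, aryne 14 is carbolithiated by 12 at C2, and the C1 aryllithium 15 so formed adds to the carbonyl of aldehyde 2. The closest known reaction type is the three-component aryne coupling in which an ortho-lithiated aryl fluoride is the aryne source, an aryllithium adds and the resulting 2-lithiobiaryl is trapped by a carbonyl electrophile. No ring is closed. The carbinol carbon C7 forms without a controlling element and is racemic, which is harmless because step 9 oxidises it. The step needs attack of 12 at C2 and not at C1: the sp-hybridised C8 on C6 withdraws electron density inductively, so the aryne is distorted towards a carbanion at the adjacent C1, attack at C2 is also the less crowded one, and the 2'-acetal oxygen of ring B can then chelate lithium at C1. It also needs chemoselective metalation, secured by the acidifying fluorine and the non-nucleophilic amide, and an excess of 2, so that 15 is captured although surplus 12 consumes part of the aldehyde.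

Step 9
Reactants: 16 the racemic diarylmethanol from step 8
Product: 17 {2-[2,4-bis(methoxymethoxy)phenyl]-5-[(methoxymethoxy)methyl]-6-{[4-(methoxymethoxy)phenyl]ethynyl}phenyl}[4-(methoxymethoxy)phenyl]methanone
Conditions: Dess–Martin periodinane, pyridine, CH2Cl2, 0 °C → rt
Reagents that add atoms: none
Why: Dess–Martin oxidation of the secondary diaryl carbinol proceeds by ligand exchange at hypervalent iodine under near-neutral conditions that spare the acetals and the alkyne, and it removes the only stereocenter.

Step 10
Reactants: 17 the diaryl ketone from step 9; 11 1-bromo-4-(methoxymethoxy)benzene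
Product: 19 {2-[2,4-bis(methoxymethoxy)phenyl]-5-[(methoxymethoxy)methyl]-6-{[4-(methoxymethoxy)phenyl]ethynyl}phenyl}bis[4-(methoxymethoxy)phenyl]methanol, via 4-(methoxymethoxy)phenyllithium 18 (not isolated)
Conditions: 11 (3 equiv), n-BuLi, THF, −78 °C; then 17, −78 → −20 °C; aq NH4Cl, −20 °C
Reagents that add atoms: none
Why: Bromine–lithium exchange gives an unhindered aryllithium whose 1,2-addition to the non-enolisable diaryl ketone yields the tertiary alcohol; C7 then carries two identical aryl groups and is no stereocenter, and the cold quench keeps the alkoxide from adding to the neighbouring alkyne.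

Step 11
Reactants: 19 the hexakis-MOM triaryl carbinol from step 10
Product: 21 selaginellin F, 4-[{2-(2,4-dihydroxyphenyl)-5-(hydroxymethyl)-6-[(4-hydroxyphenyl)ethynyl]phenyl}(4-hydroxyphenyl)methylidene]cyclohexa-2,5-dien-1-one, via deprotected triaryl carbinol 20 (not isolated)
Conditions: HCl (3 M aq), MeOH/THF, 45 °C; then phosphate buffer, pH 6
Reagents that add atoms: none
Why: Acid-catalysed acetal cleavage (transacetalisation, methanol taking up the formaldehyde unit as dimethoxymethane) frees all six hydroxyls, and the para-hydroxy-stabilised triaryl carbinol 20 ionises and loses water (E1-type dehydration) to the fuchsone-type quinone methide, only one product being possible because the two aryl rings on C7 are equivalent.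

Compound list
1 | 4-hydroxybenzaldehyde | O=Cc1ccc(O)cc1 | starting material
2 | 4-(methoxymethoxy)benzaldehyde | O=Cc1ccc(OCOC)cc1 | intermediate
3 | 1-ethynyl-4-(methoxymethoxy)benzene | COCOc1ccc(C#C)cc1 | intermediate
4 | 2-bromo-3-fluorobenzaldehyde | O=Cc1cccc(F)c1Br | starting material
5 | 3-fluoro-2-{[4-(methoxymethoxy)phenyl]ethynyl}benzaldehyde | O=Cc1cccc(F)c1C#Cc1ccc(OCOC)cc1 | intermediate
6 | (3-fluoro-2-{[4-(methoxymethoxy)phenyl]ethynyl}phenyl)methanol | OCc1cccc(F)c1C#Cc1ccc(OCOC)cc1 | intermediate
7 | 1-fluoro-3-[(methoxymethoxy)methyl]-2-{[4-(methoxymethoxy)phenyl]ethynyl}benzene | COCOCc1cccc(F)c1C#Cc1ccc(OCOC)cc1 | intermediate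
8 | 4-bromoresorcinol (4-bromobenzene-1,3-diol) | Oc1ccc(Br)c(O)c1 | starting material
9 | 1-bromo-2,4-bis(methoxymethoxy)benzene | COCOc1ccc(Br)c(OCOC)c1 | intermediate
10 | 4-bromophenol | Oc1ccc(Br)cc1 | starting material
11 | 1-bromo-4-(methoxymethoxy)benzene | COCOc1ccc(Br)cc1 | intermediate
12 | 2,4-bis(methoxymethoxy)phenyllithium | [Li]c1ccc(OCOC)cc1OCOC | intermediate (not isolated)
13 | [2-fluoro-4-[(methoxymethoxy)methyl]-3-{[4-(methoxymethoxy)phenyl]ethynyl}phenyl]lithium (lithium on C2 of ring A) | COCOCc1ccc([Li])c(F)c1C#Cc1ccc(OCOC)cc1 | intermediate (not isolated)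
14 | 4-[(methoxymethoxy)methyl]-3-{[4-(methoxymethoxy)phenyl]ethynyl}-1,2-didehydrobenzene (aryne, formal triple bond C1–C2 of ring A) | COCOCC1=C(C#Cc2ccc(OCOC)cc2)C#CC=C1 | intermediate (not isolated)
15 | [2',4'-bis(methoxymethoxy)-4-[(methoxymethoxy)methyl]-3-{[4-(methoxymethoxy)phenyl]ethynyl}-1,1'-biphenyl-2-yl]lithium (lithium on C1 of ring A) | COCOCc1ccc(-c2ccc(OCOC)cc2OCOC)c([Li])c1C#Cc1ccc(OCOC)cc1 | intermediate (not isolated)
16 | {2-[2,4-bis(methoxymethoxy)phenyl]-5-[(methoxymethoxy)methyl]-6-{[4-(methoxymethoxy)phenyl]ethynyl}phenyl}[4-(methoxymethoxy)phenyl]methanol, racemic | COCOCc1ccc(-c2ccc(OCOC)cc2OCOC)c(C(O)c2ccc(OCOC)cc2)c1C#Cc1ccc(OCOC)cc1 | intermediate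
17 | {2-[2,4-bis(methoxymethoxy)phenyl]-5-[(methoxymethoxy)methyl]-6-{[4-(methoxymethoxy)phenyl]ethynyl}phenyl}[4-(methoxymethoxy)phenyl]methanone | COCOCc1ccc(-c2ccc(OCOC)cc2OCOC)c(C(=O)c2ccc(OCOC)cc2)c1C#Cc1ccc(OCOC)cc1 | intermediate
18 | 4-(methoxymethoxy)phenyllithium | [Li]c1ccc(OCOC)cc1 | intermediate (not isolated)
19 | {2-[2,4-bis(methoxymethoxy)phenyl]-5-[(methoxymethoxy)methyl]-6-{[4-(methoxymethoxy)phenyl]ethynyl}phenyl}bis[4-(methoxymethoxy)phenyl]methanol | COCOCc1ccc(-c2ccc(OCOC)cc2OCOC)c(C(O)(c2ccc(OCOC)cc2)c2ccc(OCOC)cc2)c1C#Cc1ccc(OCOC)cc1 | intermediate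
20 | {2-(2,4-dihydroxyphenyl)-5-(hydroxymethyl)-6-[(4-hydroxyphenyl)ethynyl]phenyl}bis(4-hydroxyphenyl)methanol | OCc1ccc(-c2ccc(O)cc2O)c(C(O)(c2ccc(O)cc2)c2ccc(O)cc2)c1C#Cc1ccc(O)cc1 | intermediate (not isolated)
21 | selaginellin F | O=C1C=CC(=C(c2ccc(O)cc2)c2c(-c3ccc(O)cc3O)ccc(CO)c2C#Cc2ccc(O)cc2)C=C1 | target

Total step count: 11. Longest linear sequence: 9 steps (steps 1, 2, 3, 4, 5, 8, 9, 10, 11).

Steps most likely to fail

Step 8. The amine set free in the lithiation may return a proton to the C1 aryllithium 15, or the amide may itself add to aryne 14, before the aldehyde is introduced; surplus 12 also competes with 15 for the aldehyde. The fallback is free of amine at the coupling stage and separates the two bond formations. It sets out from 7, which is lithiated at C2 as before (lithium 2,2,6,6-tetramethylpiperidide, THF, −78 °C) and quenched with iodine at −78 °C, below the temperature of LiF loss. This ortho-lithiation and iodination should give 2-fluoro-1-iodo-4-[(methoxymethoxy)methyl]-3-{[4-(methoxymethoxy)phenyl]ethynyl}benzene F1, which is isolated. F1 and aryllithium 12 (THF, −78 → −30 °C) then enter the halogen-transfer chain known for ortho-dihaloarenes and aryllithiums: iodine–lithium exchange gives 13, LiF loss gives 14, 12 adds at C2, and 15 takes iodine from a further molecule of F1. The expected product is 2-iodo-2',4'-bis(methoxymethoxy)-4-[(methoxymethoxy)methyl]-3-{[4-(methoxymethoxy)phenyl]ethynyl}-1,1'-biphenyl F2, formed with no proton source in the flask. Iodine–lithium exchange on purified F2 (n-BuLi, THF, −78 °C) regenerates 15 alone, and addition of one equivalent of 2 comes back to the route at 16.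

Step 11. The cation at C7 may be captured by the 2'-hydroxyl of ring B (closure of a six-membered cyclic ether) in competition with proton loss to the quinone methide; liberated formaldehyde may also alkylate the electron-rich ring B if it escapes the methanol. The fallback sets out from 19 and accepts the closure: HCl in methanol at room temperature, run to complete acetal cleavage, should give 6,6-bis(4-hydroxyphenyl)-8-(hydroxymethyl)-7-[(4-hydroxyphenyl)ethynyl]-6H-benzo[c]chromen-3-ol F3. Dilute aqueous NaOH under argon then opens the ring, the phenoxide of a C6 aryl group expelling the ring B aryloxide (a retro-oxa-Michael elimination of the kind that opens the closed forms of phthalein dyes in base). Acidification to pH 6 with phosphate buffer comes back to the route at 21.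

Step 10. The 1,2-addition at the congested carbonyl of 17, flanked by ring B and the alkyne, may be slow, so that electron transfer, reduction or recovery of ketone takes over. The fallback forms C1–C7 with both C7 aryl groups already in place. Purchased 4,4'-dihydroxybenzophenone is protected (MOMCl, i-Pr2NEt, CH2Cl2) to bis[4-(methoxymethoxy)phenyl]methanone F4. The fallback then sets out from 7 and 9, which are taken through the protocol of step 8 with F4 in place of aldehyde 2. The C1 aryllithium 15 adds to the unhindered diaryl ketone, as 2-lithiobiaryls do with benzophenones, and this comes back to the route at 19 without passing through 16 and 17.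

Further compounds
F1 | step 8 | 2-fluoro-1-iodo-4-[(methoxymethoxy)methyl]-3-{[4-(methoxymethoxy)phenyl]ethynyl}benzene | COCOCc1ccc(I)c(F)c1C#Cc1ccc(OCOC)cc1
F2 | step 8 | 2-iodo-2',4'-bis(methoxymethoxy)-4-[(methoxymethoxy)methyl]-3-{[4-(methoxymethoxy)phenyl]ethynyl}-1,1'-biphenyl | COCOCc1ccc(-c2ccc(OCOC)cc2OCOC)c(I)c1C#Cc1ccc(OCOC)cc1
F3 | step 11 | 6,6-bis(4-hydroxyphenyl)-8-(hydroxymethyl)-7-[(4-hydroxyphenyl)ethynyl]-6H-benzo[c]chromen-3-ol | OCc1ccc2-c3ccc(O)cc3OC(c3ccc(O)cc3)(c3ccc(O)cc3)c2c1C#Cc1ccc(O)cc1
F4 | step 10 | bis[4-(methoxymethoxy)phenyl]methanone | COCOc1ccc(cc1)C(=O)c1ccc(OCOC)cc1
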